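**Retrosynthetic overview**
- The butenolide is attached near the end by a B-alkyl Suzuki–Miyaura coupling (C12–C13) onto a C9 vinyl group. The 6α-acetoxy group and H-5α come from α-face hydroboration of a C5=C6 alkene.
- Enabling feature: ring B holds the tetrasubstituted C8=C9 bond between the C7 methylene and quaternary C10, and its C5–H/C6–O pair is the hydration retron of a C5=C6 alkene. Ring B is therefore a cyclohexa-1,4-diene, the [4+2] adduct of but-2-ynal (C17–C8≡C9–C11) and a ring A 1-vinylcyclohexene (C7=C6–C5=C10).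
- The diene comes from a ring A ketone by enol triflation and Stille vinylation. Its stereocentres C2 and C4 come from enantioselective deprotonation of a meso 4-silyloxy-2,6-dimethylcyclohexanone followed by axial hydroxymethylation; the meso ketone comes from 2,6-dimethylhydroquinone.
- Ring order: ring A (hydrogenated arene), then ring B (Diels–Alder), then the preformed butenolide ring is coupled on.

Key step: step 10

Numbering remark: positions are given in labdane numbering (ring A = C1–C5, C10; ring B = C5–C10; side chain C11–C16; C17 on C8; C18/C19 on C4; C20 on C10); α/β refer to the usual drawing with C20 β; TBS = tert-butyldimethylsilyl, TMS = trimethylsilyl.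

Assumption: the (S,S)-amide of step 4 is taken to remove the axial α-proton that leads to 7, by analogy with the sense reported for 4-substituted cyclohexanones; if the two methyl groups reverse that sense, the (R,R)-amide is used and nothing else changes.

**Step 1**
Reactants: 1 2,6-dimethylbenzene-1,4-diol
Product: 2 2,6-dimethylcyclohexane-1,4-diol (all-cis isomer expected to predominate)
Conditions: H2 (50 bar), 5% Rh/Al2O3, iPrOH, 60 °C
Reagents that add atoms: none
Why: Heterogeneous arene hydrogenation over rhodium adds hydrogen to one ring face with little C–O hydrogenolysis, so the all-cis diol should be the main product.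

**Step 2**
Reactants: 2 2,6-dimethylcyclohexane-1,4-diol
Product: 3 all-cis-4-(TBS-oxy)-2,6-dimethylcyclohexan-1-ol
Conditions: TBSCl (1.05 equiv), imidazole, DMF, 0 °C
Reagents that add atoms: tert-butyldimethylsilyl chloride, CC(C)(C)[Si](C)(C)Cl
Why: Standard silyl ether formation should select the unhindered equatorial hydroxyl over the axial hydroxyl flanked by two methyl-bearing carbons.

**Step 3**
Reactants: 3 all-cis-4-(TBS-oxy)-2,6-dimethylcyclohexan-1-ol
Product: 5 all-cis-4-(TBS-oxy)-2,6-dimethylcyclohexan-1-one (meso), via ketone epimer mixture 4 (not isolated)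
Conditions: IBX, DMSO, rt; then DBU (0.2 equiv), CH2Cl2, rt; chromatography
Reagents that add atoms: none
Why: IBX oxidation of the hindered secondary alcohol followed by base equilibration (enolization) of the two α-carbons should place both methyl groups equatorial; any isomer with a trans silyloxy group cannot epimerize and is removed by chromatography.

**Step 4**
Reactants: 5 meso ketone
Product: 7 (4R,6S)-4-(TBS-oxy)-2,6-dimethyl-1-(TMS-oxy)cyclohex-1-ene, via lithium enolate 6 (not isolated)
Conditions: (S,S)-bis(1-phenylethyl)amine, n-BuLi, LiCl, TMSCl (in situ quench), THF, −100 → −78 °C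
Reagents that add atoms: chlorotrimethylsilane, C[Si](C)(C)Cl
Why: Enantiotopic-proton-selective deprotonation of a meso ketone by a chiral lithium amide with internal silyl quench (asymmetric desymmetrization) should fix the absolute configuration of the silyloxy carbon relative to the enol carbon and deliver a single enol ether regioisomer.

**Step 5**
Reactants: 7 TMS enol ether
Product: 8 (2R,4R,6S)-4-(TBS-oxy)-2-(hydroxymethyl)-2,6-dimethylcyclohexan-1-one
Conditions: 37% aq. HCHO, Sc(OTf)3 (10 mol %), THF, 0 °C → rt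
Reagents that add atoms: formaldehyde, C=O
Why: In this Lewis acid-catalysed aqueous Mukaiyama aldol (hydroxymethylation), formaldehyde should attack the tetrasubstituted enol carbon axially, on the face of the axial hydrogen at the silyloxy carbon, so the new quaternary centre carries CH2OH trans to the equatorial OTBS group.

**Step 6**
Reactants: 8 hydroxymethyl ketone
Product: 9 (2R,4R,6S)-4-(TBS-oxy)-2-[(TBS-oxy)methyl]-2,6-dimethylcyclohexan-1-one
Conditions: TBSCl, imidazole, DMF, rt
Reagents that add atoms: tert-butyldimethylsilyl chloride, CC(C)(C)[Si](C)(C)Cl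
Why: Silylation of the primary neopentyl alcohol removes the retro-aldol liability and provides the bulky group that later shields the β-face of the diene.

**Step 7**
Reactants: 9 bis-silyl ketone
Product: 11 (4R,6R)-4-(TBS-oxy)-6-[(TBS-oxy)methyl]-2,6-dimethylcyclohex-1-en-1-yl trifluoromethanesulfonate, via potassium enolate 10 (not isolated)
Conditions: KN(SiMe3)2, THF, −78 °C; then PhNTf2, −78 → 0 °C
Reagents that add atoms: N-phenylbis(trifluoromethanesulfonimide), O=S(=O)(N(c1ccccc1)S(=O)(=O)C(F)(F)F)C(F)(F)F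
Why: The ketone has a single enolizable α-carbon (the other is quaternary), so enolate O-triflation should give one enol triflate; the methyl-bearing stereocentre is erased as intended.

**Step 8**
Reactants: 11 enol triflate
Product: 12 (4R,6S)-4-(TBS-oxy)-6-[(TBS-oxy)methyl]-1-ethenyl-2,6-dimethylcyclohex-1-ene
Conditions: tributyl(vinyl)stannane, Pd(PPh3)4 (5 mol %), LiCl, THF, 65 °C
Reagents that add atoms: tributyl(vinyl)stannane, C=C[Sn](CCCC)(CCCC)CCCC
Why: Stille coupling of hindered 2,6,6-trisubstituted cyclohexenyl triflates with vinylstannanes is a standard entry to 1-vinylcyclohexene dienes.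

**Step 9**
Reactants: 13 but-2-yn-1-ol
Product: 14 but-2-ynal
Conditions: activated MnO2 (excess), CH2Cl2, rt; filtered solution used directly
Reagents that add atoms: none
Why: MnO2 oxidizes propargylic alcohols to ynals without over-oxidation, and the volatile aldehyde is handled only in solution.

**Step 10**
Reactants: 12 ring A diene; 14 but-2-ynal
Product: 15 (5S,7R,8aS)-7-(TBS-oxy)-5-[(TBS-oxy)methyl]-2,5,8a-trimethyl-3,5,6,7,8,8a-hexahydronaphthalene-1-carbaldehyde
Conditions: Me2AlCl (0.3 equiv), CH2Cl2, −78 → −30 °C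
Reagents that add atoms: none
Why: This is a Lewis acid-activated intermolecular Diels–Alder reaction between the s-cis 1-vinylcyclohexene unit of 12 and the ynal, concerted but asynchronous (the unsubstituted vinyl terminus bonds first to the methyl-bearing β-carbon of the aluminium-bound ynal, then the formyl-bearing α-carbon bonds to the methyl-bearing ring carbon); the closest known reaction type is the thermal cycloaddition of 2,6,6-trialkyl-1-vinylcyclohexenes with acetylenic esters used to build drimane skeletons. Ring B is closed by this intermolecular [4+2] cycloaddition, both new σ-bonds forming on one face of the diene, to give a cyclohexa-1,4-diene. The only new stereocentre, quaternary C10, is controlled by the pseudoaxial CH2OTBS group on neighbouring C4: the equatorial C2 OTBS group locks this half-chair (the flipped form would place OTBS and the C4 methyl syn-diaxial), so the dienophile should add to the opposite α-face and leave the angular methyl cis to CH2OTBS. The step needs regioselectivity, secured by matched polarization (nucleophilic unsubstituted diene terminus with positive charge building at the fully substituted terminus, electrophilic ynal β-carbon), which puts the methyl on C8 and the formyl on C9. It also needs chemoselectivity for C≡C over C=O and survival of the silyl ethers, secured by the aprotic substoichiometric Lewis acid at low temperature. The adduct cannot aromatize because C10 is quaternary.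

**Step 11**
Reactants: 15 Diels–Alder adduct
Product: 17 (1S,4aS,6R,8S,8aR)-6-(TBS-oxy)-8-[(TBS-oxy)methyl]-4-(hydroxymethyl)-3,4a,8-trimethyl-1,2,4a,5,6,7,8,8a-octahydronaphthalen-1-ol, via alkylborane 16 (not isolated)
Conditions: BH3·THF (3 equiv), THF, 0 °C → rt; then NaOH, 30% H2O2, 0 °C → rt
Reagents that add atoms: hydrogen peroxide, OO
Why: Borane reduces the aldehyde and hydroborates the trisubstituted C5=C6 bond with boron on C6; syn addition from the α-face, opposite the axial C20 methyl and C19 CH2OTBS groups, sets H-5α (trans ring fusion) and, after oxidation with retention, the 6α-hydroxyl, as in hydroboration of Δ5-steroids, while the hindered tetrasubstituted C8=C9 bond should not react.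

**Step 12**
Reactants: 17 diol
Product: 18 (4S,4aR,5S,7R,8aS)-7-(TBS-oxy)-5-[(TBS-oxy)methyl]-4-hydroxy-2,5,8a-trimethyl-3,4,4a,5,6,7,8,8a-octahydronaphthalene-1-carbaldehyde
Conditions: activated MnO2 (excess), CH2Cl2, rt
Reagents that add atoms: none
Why: MnO2 oxidizes only the allylic primary alcohol and leaves the saturated secondary C6 alcohol.

**Step 13**
Reactants: 18 hydroxy enal
Product: 19 (1S,4aS,6R,8S,8aR)-6-(TBS-oxy)-8-[(TBS-oxy)methyl]-4-ethenyl-3,4a,8-trimethyl-1,2,4a,5,6,7,8,8a-octahydronaphthalen-1-ol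
Conditions: MePPh3Br (3 equiv), KOtBu (3 equiv), THF, 0 °C → rt
Reagents that add atoms: methyltriphenylphosphonium bromide, C[P+](c1ccccc1)(c1ccccc1)c1ccccc1.[Br-]
Why: Wittig methylenation of hindered β,β-disubstituted enals of the β-cyclocitral type is well established, and the free hydroxyl is carried as its alkoxide by the excess ylide.

**Step 14**
Reactants: 19 hydroxy diene
Product: 20 (1S,4aS,6R,8S,8aR)-6-(TBS-oxy)-8-[(TBS-oxy)methyl]-4-ethenyl-3,4a,8-trimethyl-1,2,4a,5,6,7,8,8a-octahydronaphthalen-1-yl acetate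
Conditions: Ac2O, DMAP (cat.), pyridine, rt
Reagents that add atoms: acetic anhydride, CC(=O)OC(C)=O
Why: DMAP-catalysed acylation installs the only ester of the target on the equatorial 6α-hydroxyl while the other two hydroxyls are still silylated.

**Step 15**
Reactants: 20 acetoxy diene; 21 4-bromofuran-2(5H)-one
Product: 23 (1S,4aS,6R,8S,8aR)-6-(TBS-oxy)-8-[(TBS-oxy)methyl]-3,4a,8-trimethyl-4-[2-(5-oxo-2,5-dihydrofuran-3-yl)ethyl]-1,2,4a,5,6,7,8,8a-octahydronaphthalen-1-yl acetate, via B-alkyl-9-BBN adduct 22 (not isolated)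
Conditions: 9-BBN (1.3 equiv), THF, 0 °C → rt; then 21, PdCl2(dppf) (5 mol %), AsPh3, 3 M aq. K3PO4, DMF, rt
Reagents that add atoms: none
Why: 9-BBN should hydroborate only the terminal vinyl group, anti-Markovnikov, and the primary alkylborane then undergoes B-alkyl Suzuki–Miyaura coupling with the β-bromobutenolide to form the C12–C13 bond.

**Step 16**
Reactants: 23 bis-silyl ether
Product: 24 (1S,4aS,6R,8S,8aR)-6-hydroxy-8-(hydroxymethyl)-3,4a,8-trimethyl-4-[2-(5-oxo-2,5-dihydrofuran-3-yl)ethyl]-1,2,4a,5,6,7,8,8a-octahydronaphthalen-1-yl acetate (CNP0231903.1)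
Conditions: HF·pyridine, THF/pyridine, 0 °C → rt
Reagents that add atoms: none
Why: Fluoride cleavage of both TBS ethers under mildly acidic conditions should leave the acetate, the butenolide and the tetrasubstituted alkene untouched, with no acyl migration because the 6α-acetate and the 19-hydroxyl lie on opposite faces.

**Compound list**
1 | 2,6-dimethylbenzene-1,4-diol (2,6-dimethylhydroquinone) | Cc1cc(O)cc(C)c1O | starting material
2 | 2,6-dimethylcyclohexane-1,4-diol (all-cis isomer shown; main component of the hydrogenation mixture) | C[C@@H]1C[C@H](O)C[C@H](C)[C@@H]1O | intermediate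
3 | all-cis-4-[(tert-butyldimethylsilyl)oxy]-2,6-dimethylcyclohexan-1-ol | C[C@@H]1C[C@H](O[Si](C)(C)C(C)(C)C)C[C@H](C)[C@@H]1O | intermediate
4 | 4-[(tert-butyldimethylsilyl)oxy]-2,6-dimethylcyclohexan-1-one, mixture of methyl epimers (not isolated) | CC1CC(O[Si](C)(C)C(C)(C)C)CC(C)C1=O | intermediate
5 | (2R,6S)-4-[(tert-butyldimethylsilyl)oxy]-2,6-dimethylcyclohexan-1-one, all-cis (meso) | C[C@@H]1C[C@H](O[Si](C)(C)C(C)(C)C)C[C@H](C)C1=O | intermediate
6 | lithium (4R,6S)-4-[(tert-butyldimethylsilyl)oxy]-2,6-dimethylcyclohex-1-en-1-olate (not isolated) | CC1=C(O[Li])[C@@H](C)C[C@@H](O[Si](C)(C)C(C)(C)C)C1 | intermediate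
7 | (4R,6S)-4-[(tert-butyldimethylsilyl)oxy]-2,6-dimethyl-1-[(trimethylsilyl)oxy]cyclohex-1-ene (silyloxy and remaining methyl cis) | CC1=C(O[Si](C)(C)C)[C@@H](C)C[C@@H](O[Si](C)(C)C(C)(C)C)C1 | intermediate
8 | (2R,4R,6S)-4-[(tert-butyldimethylsilyl)oxy]-2-(hydroxymethyl)-2,6-dimethylcyclohexan-1-one (CH2OH trans to OTBS) | O=C1[C@@H](C)C[C@@H](O[Si](C)(C)C(C)(C)C)C[C@]1(C)CO | intermediate
9 | (2R,4R,6S)-4-[(tert-butyldimethylsilyl)oxy]-2-{[(tert-butyldimethylsilyl)oxy]methyl}-2,6-dimethylcyclohexan-1-one | O=C1[C@@H](C)C[C@@H](O[Si](C)(C)C(C)(C)C)C[C@]1(C)CO[Si](C)(C)C(C)(C)C | intermediate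
10 | potassium (4R,6R)-4-[(tert-butyldimethylsilyl)oxy]-6-{[(tert-butyldimethylsilyl)oxy]methyl}-2,6-dimethylcyclohex-1-en-1-olate (not isolated) | CC1=C(O[K])[C@@](C)(CO[Si](C)(C)C(C)(C)C)C[C@H](O[Si](C)(C)C(C)(C)C)C1 | intermediate
11 | (4R,6R)-4-[(tert-butyldimethylsilyl)oxy]-6-{[(tert-butyldimethylsilyl)oxy]methyl}-2,6-dimethylcyclohex-1-en-1-yl trifluoromethanesulfonate | CC1=C(OS(=O)(=O)C(F)(F)F)[C@@](C)(CO[Si](C)(C)C(C)(C)C)C[C@H](O[Si](C)(C)C(C)(C)C)C1 | intermediate
12 | (4R,6S)-4-[(tert-butyldimethylsilyl)oxy]-6-{[(tert-butyldimethylsilyl)oxy]methyl}-1-ethenyl-2,6-dimethylcyclohex-1-ene | C=CC1=C(C)C[C@@H](O[Si](C)(C)C(C)(C)C)C[C@]1(C)CO[Si](C)(C)C(C)(C)C | intermediate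
13 | but-2-yn-1-ol | CC#CCO | starting material
14 | but-2-ynal | CC#CC=O | intermediate
15 | (5S,7R,8aS)-7-[(tert-butyldimethylsilyl)oxy]-5-{[(tert-butyldimethylsilyl)oxy]methyl}-2,5,8a-trimethyl-3,5,6,7,8,8a-hexahydronaphthalene-1-carbaldehyde (labda-5,8-dien-11-al core; C20 cis to C19) | O=CC1=C(C)CC=C2[C@@](C)(CO[Si](C)(C)C(C)(C)C)C[C@H](O[Si](C)(C)C(C)(C)C)C[C@]12C | intermediate
16 | 6α-boryl 11-O-boryl derivative of 17 (representative monomeric alkylborane, not isolated) | B[C@H]1CC(C)=C(COB)[C@@]2(C)C[C@@H](O[Si](C)(C)C(C)(C)C)C[C@](C)(CO[Si](C)(C)C(C)(C)C)[C@H]12 | intermediate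
17 | (1S,4aS,6R,8S,8aR)-6-[(tert-butyldimethylsilyl)oxy]-8-{[(tert-butyldimethylsilyl)oxy]methyl}-4-(hydroxymethyl)-3,4a,8-trimethyl-1,2,4a,5,6,7,8,8a-octahydronaphthalen-1-ol (6α,11-diol, H-5α) | O[C@H]1CC(C)=C(CO)[C@@]2(C)C[C@@H](O[Si](C)(C)C(C)(C)C)C[C@](C)(CO[Si](C)(C)C(C)(C)C)[C@H]12 | intermediate
18 | (4S,4aR,5S,7R,8aS)-7-[(tert-butyldimethylsilyl)oxy]-5-{[(tert-butyldimethylsilyl)oxy]methyl}-4-hydroxy-2,5,8a-trimethyl-3,4,4a,5,6,7,8,8a-octahydronaphthalene-1-carbaldehyde | O[C@H]1CC(C)=C(C=O)[C@@]2(C)C[C@@H](O[Si](C)(C)C(C)(C)C)C[C@](C)(CO[Si](C)(C)C(C)(C)C)[C@H]12 | intermediate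
19 | (1S,4aS,6R,8S,8aR)-6-[(tert-butyldimethylsilyl)oxy]-8-{[(tert-butyldimethylsilyl)oxy]methyl}-4-ethenyl-3,4a,8-trimethyl-1,2,4a,5,6,7,8,8a-octahydronaphthalen-1-ol | O[C@H]1CC(C)=C(C=C)[C@@]2(C)C[C@@H](O[Si](C)(C)C(C)(C)C)C[C@](C)(CO[Si](C)(C)C(C)(C)C)[C@H]12 | intermediate
20 | (1S,4aS,6R,8S,8aR)-6-[(tert-butyldimethylsilyl)oxy]-8-{[(tert-butyldimethylsilyl)oxy]methyl}-4-ethenyl-3,4a,8-trimethyl-1,2,4a,5,6,7,8,8a-octahydronaphthalen-1-yl acetate | CC(=O)O[C@H]1CC(C)=C(C=C)[C@@]2(C)C[C@@H](O[Si](C)(C)C(C)(C)C)C[C@](C)(CO[Si](C)(C)C(C)(C)C)[C@H]12 | intermediate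
21 | 4-bromofuran-2(5H)-one | O=C1C=C(Br)CO1 | starting material
22 | 9-{2-[(1S,4aS,6R,8S,8aR)-1-acetoxy-6-(TBS-oxy)-8-(TBS-oxymethyl)-3,4a,8-trimethyl-octahydronaphthalen-4-yl]ethyl}-9-borabicyclo[3.3.1]nonane (not isolated) | CC(=O)O[C@H]1CC(C)=C(CCB2C3CCCC2CCC3)[C@@]2(C)C[C@@H](O[Si](C)(C)C(C)(C)C)C[C@](C)(CO[Si](C)(C)C(C)(C)C)[C@H]12 | intermediate
23 | (1S,4aS,6R,8S,8aR)-6-[(tert-butyldimethylsilyl)oxy]-8-{[(tert-butyldimethylsilyl)oxy]methyl}-3,4a,8-trimethyl-4-[2-(5-oxo-2,5-dihydrofuran-3-yl)ethyl]-1,2,4a,5,6,7,8,8a-octahydronaphthalen-1-yl acetate | CC(=O)O[C@H]1CC(C)=C(CCC2=CC(=O)OC2)[C@@]2(C)C[C@@H](O[Si](C)(C)C(C)(C)C)C[C@](C)(CO[Si](C)(C)C(C)(C)C)[C@H]12 | intermediate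
24 | (1S,4aS,6R,8S,8aR)-6-hydroxy-8-(hydroxymethyl)-3,4a,8-trimethyl-4-[2-(5-oxo-2,5-dihydrofuran-3-yl)ethyl]-1,2,4a,5,6,7,8,8a-octahydronaphthalen-1-yl acetate (6α-acetoxy-2α,19-dihydroxylabda-8,13-dien-15,16-olide) | CC(=O)O[C@H]1CC(C)=C(CCC2=CC(=O)OC2)[C@@]2(C)C[C@@H](O)C[C@](C)(CO)[C@H]12 | target

**Step count and risks**
Total step count: 16. Longest linear sequence: 15 steps (steps 1–8 and 10–16; step 9 is a one-step branch).

Steps most likely to fail:

1. Step 10. The twisted, fully substituted diene terminus may react too slowly at the low temperature that the Lewis acid-bound ynal tolerates, so that oligomerization of the ynal competes, and facial selectivity may erode if the mixture has to be warmed. Fallback: setting out from diene 12, ethyl but-2-ynoate (commercial) serves as dienophile with stoichiometric EtAlCl2 in toluene (or neat at 130 °C), conditions an ester tolerates, to give ethyl ester adduct F1. BH3·THF then hydroborates C5=C6 from the α-face without touching the ester to give C6 alkylborane F2, which alkaline H2O2 converts into 6α-hydroxy ester F3. LiAlH4 in THF at 0 °C reduces the ester to the allylic alcohol, and the route is rejoined at diol 17.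

2. Step 4. The chiral amide may discriminate the two enantiotopic axial α-protons insufficiently, giving enol ether of low enantiomeric purity that cannot be upgraded later. Fallback: setting out from meso ketone 5, soft enolization (TMSOTf, Et3N, CH2Cl2, 0 °C) gives enol ether 7 as a racemate together with its enantiomer, ent-enol ether F4. Hydroxymethylation as in step 5 gives 8 together with its enantiomer, ent-hydroxymethyl ketone F5. Lipase-catalysed transesterification with vinyl acetate (immobilized Candida antarctica lipase B, tert-butyl methyl ether), with an enzyme selected to acylate F5, converts it into ent-acetate F6, which is separated, and the unreacted alcohol returns to the route as compound 8.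

3. Step 15. Base-induced degradation of the bromobutenolide, partial hydrolysis of the acetate and protodeboronation may outpace transmetalation. Fallback: setting out from acetate 20, the 9-BBN adduct 22 is oxidized with NaBO3·4H2O (THF/H2O, rt) to primary alcohol F7. I2, PPh3 and imidazole (Appel reaction) give iodide F8. Zinc dust with LiCl in THF inserts to give alkylzinc iodide F9, which undergoes base-free Negishi coupling with 21 under Pd(PPh3)4 catalysis, and the route is rejoined at 23.

**Further compounds**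
F1 | step 10 | ethyl (5S,7R,8aS)-7-[(tert-butyldimethylsilyl)oxy]-5-{[(tert-butyldimethylsilyl)oxy]methyl}-2,5,8a-trimethyl-3,5,6,7,8,8a-hexahydronaphthalene-1-carboxylate | CCOC(=O)C1=C(C)CC=C2[C@@](C)(CO[Si](C)(C)C(C)(C)C)C[C@H](O[Si](C)(C)C(C)(C)C)C[C@]12C
F2 | step 10 | 6α-boryl derivative of F3 (representative monomeric alkylborane) | B[C@H]1CC(C)=C(C(=O)OCC)[C@@]2(C)C[C@@H](O[Si](C)(C)C(C)(C)C)C[C@](C)(CO[Si](C)(C)C(C)(C)C)[C@H]12
F3 | step 10 | ethyl (4S,4aR,5S,7R,8aS)-7-[(tert-butyldimethylsilyl)oxy]-5-{[(tert-butyldimethylsilyl)oxy]methyl}-4-hydroxy-2,5,8a-trimethyl-3,4,4a,5,6,7,8,8a-octahydronaphthalene-1-carboxylate | O[C@H]1CC(C)=C(C(=O)OCC)[C@@]2(C)C[C@@H](O[Si](C)(C)C(C)(C)C)C[C@](C)(CO[Si](C)(C)C(C)(C)C)[C@H]12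
F4 | step 4 | (4S,6R)-4-[(tert-butyldimethylsilyl)oxy]-2,6-dimethyl-1-[(trimethylsilyl)oxy]cyclohex-1-ene (enantiomer of 7) | CC1=C(O[Si](C)(C)C)[C@H](C)C[C@H](O[Si](C)(C)C(C)(C)C)C1
F5 | step 4 | (2S,4S,6R)-4-[(tert-butyldimethylsilyl)oxy]-2-(hydroxymethyl)-2,6-dimethylcyclohexan-1-one (enantiomer of 8) | O=C1[C@H](C)C[C@H](O[Si](C)(C)C(C)(C)C)C[C@@]1(C)CO
F6 | step 4 | [(1S,3R,5S)-5-[(tert-butyldimethylsilyl)oxy]-1,3-dimethyl-2-oxocyclohexyl]methyl acetate (acetate of F5) | O=C1[C@H](C)C[C@H](O[Si](C)(C)C(C)(C)C)C[C@@]1(C)COC(C)=O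
F7 | step 15 | (1S,4aS,6R,8S,8aR)-6-[(tert-butyldimethylsilyl)oxy]-8-{[(tert-butyldimethylsilyl)oxy]methyl}-4-(2-hydroxyethyl)-3,4a,8-trimethyl-1,2,4a,5,6,7,8,8a-octahydronaphthalen-1-yl acetate | CC(=O)O[C@H]1CC(C)=C(CCO)[C@@]2(C)C[C@@H](O[Si](C)(C)C(C)(C)C)C[C@](C)(CO[Si](C)(C)C(C)(C)C)[C@H]12
F8 | step 15 | (1S,4aS,6R,8S,8aR)-6-[(tert-butyldimethylsilyl)oxy]-8-{[(tert-butyldimethylsilyl)oxy]methyl}-4-(2-iodoethyl)-3,4a,8-trimethyl-1,2,4a,5,6,7,8,8a-octahydronaphthalen-1-yl acetate | CC(=O)O[C@H]1CC(C)=C(CCI)[C@@]2(C)C[C@@H](O[Si](C)(C)C(C)(C)C)C[C@](C)(CO[Si](C)(C)C(C)(C)C)[C@H]12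
F9 | step 15 | alkylzinc iodide from F8 (C12–ZnI) | CC(=O)O[C@H]1CC(C)=C(CC[Zn]I)[C@@]2(C)C[C@@H](O[Si](C)(C)C(C)(C)C)C[C@](C)(CO[Si](C)(C)C(C)(C)C)[C@H]12
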